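**Retrosynthetic overview**

1. Feature used (drimane numbering): ring A (C1–C5, C10) carries no functional group, and its quaternary C4 (gem-dimethyl) sits on ring-fusion carbon C5, next to the only unsaturation of ring B (C5=C6).
2. Key disconnection: C5–C10 and C3–C4 together, by an intramolecular Diels–Alder reaction of a C4=C5 β,β-dimethyl enone (C6 ketone in the tether C6–C9) with an (E)-diene (C10=C1–C2=C3) on C9. The C6 ketone later becomes the C5=C6 alkene.
3. Trienone: C5–C6 by Grignard addition to a C6 aldehyde, C10=C1 by Wittig olefination of a lactol. C8 comes from (R)-4-methyl-δ-valerolactone and C9 from two enolate alkylations of it (benzylic bromide, then MeI anti to the C8 methyl).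
4. Arene: 2,4,5-trihydroxybenzaldehyde, with C4'/C5' oxygens as benzyl ethers and the C2' oxygen as a silyl ether. C3' formylation, C2' sulfation and debenzylation come last.
5. Ring order: the arene is bought; rings B and A close together in step 13.

Key step: step 13

Remark: drimane numbering is used in the text (C11 benzylic, arene C1'–C6'), Ar stands for 4,5-bis(benzyloxy)-2-(triisopropylsilyloxy)phenyl, and hydrogen sulfates 28 and 29 are drawn as free acids although they are handled as sodium salts until a last cation exchange.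

**Route**

Step 1
Reactants: 1 2,4,5-trihydroxybenzaldehyde
Product: 2 4,5-bis(benzyloxy)-2-hydroxybenzaldehyde
Conditions: BnBr (2.05 equiv), K2CO3 (2.1 equiv), DMF, 0 °C to rt, argon
Reagents that add atoms: benzyl bromide, BrCc1ccccc1
Why: Williamson etherification in which the C2' hydroxyl, held in a hydrogen bond to the aldehyde, is the least nucleophilic of the three, so two equivalents of benzyl bromide should end on the C4' and C5' oxygens.

Step 2
Reactants: 2 4,5-bis(benzyloxy)-2-hydroxybenzaldehyde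
Product: 3 4,5-bis(benzyloxy)-2-(triisopropylsilyloxy)benzaldehyde
Conditions: i-Pr3SiCl, imidazole, DMF, 40 °C
Reagents that add atoms: chlorotriisopropylsilane, CC(C)[Si](Cl)(C(C)C)C(C)C
Why: Silylation of the remaining phenol, the triisopropylsilyl ether being chosen because it should withstand enolates, hydrides, the Grignard reagent and MeAlCl2 and is later removed by fluoride without touching the benzyl ethers.

Step 3
Reactants: 3 4,5-bis(benzyloxy)-2-(triisopropylsilyloxy)benzaldehyde
Product: 4 [4,5-bis(benzyloxy)-2-(triisopropylsilyloxy)phenyl]methanol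
Conditions: NaBH4, THF–MeOH, 0 °C
Reagents that add atoms: none
Why: Borohydride reduction of the aldehyde, run cold in methanol so that the benzylic alkoxide is protonated before the silyl group can migrate to it.

Step 4
Reactants: 4 [4,5-bis(benzyloxy)-2-(triisopropylsilyloxy)phenyl]methanol
Product: 5 4,5-bis(benzyloxy)-2-(triisopropylsilyloxy)benzyl bromide
Conditions: CBr4, PPh3, CH2Cl2, 0 °C; used crude at once
Reagents that add atoms: tetrabromomethane, BrC(Br)(Br)Br
Why: Appel bromination under neutral conditions gives the electron-rich benzylic bromide, which is not stored because it ionises easily.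

Step 5
Reactants: 6 (R)-5-methoxy-3-methyl-5-oxopentanoic acid (methyl hydrogen (R)-3-methylglutarate)
Product: 8 (R)-4-methyltetrahydro-2H-pyran-2-one, via hydroxy ester 7 (not isolated)
Conditions: BH3·SMe2, THF, 0 °C to rt; then TsOH (cat.), toluene, 60 °C
Reagents that add atoms: none
Why: Borane reduces the free carboxylic acid much faster than the ester and the hydroxy ester then lactonises under acid catalysis, so the methyl-bearing centre (later C8) is carried unchanged from 6.

Step 6
Reactants: 8 (R)-4-methyltetrahydro-2H-pyran-2-one; 5 4,5-bis(benzyloxy)-2-(triisopropylsilyloxy)benzyl bromide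
Product: 10 (3S,4R)-3-(ArCH2)-4-methyltetrahydro-2H-pyran-2-one, via lithium enolate 9 (not isolated)
Conditions: LiN(i-Pr)2 (1.05 equiv), THF, −78 °C; then 5, −78 to −40 °C
Reagents that add atoms: none
Why: Alkylation of the lactone lithium enolate (SN2 on the benzylic bromide) forms the C9–C11 bond; the electrophile should enter anti to the C8 methyl, but this configuration does not matter because C9 is enolised again in step 7.

Step 7
Reactants: 10 (3S,4R)-3-(ArCH2)-4-methyltetrahydro-2H-pyran-2-one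
Product: 12 (3R,4R)-3-(ArCH2)-3,4-dimethyltetrahydro-2H-pyran-2-one, via lithium enolate 11 (not isolated)
Conditions: LiN(i-Pr)2 (1.2 equiv), THF–DMPU, −78 °C; then MeI, −78 to −30 °C
Reagents that add atoms: iodomethane, CI
Why: Second enolate alkylation builds quaternary C9: in the tetrasubstituted enolate, allylic strain with the arylmethyl group holds the C8 methyl pseudo-axial, so iodomethane should attack the opposite face and place the new methyl trans and the arylmethyl group cis to the C8 methyl (substrate control by C8).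

Step 8
Reactants: 12 (3R,4R)-3-(ArCH2)-3,4-dimethyltetrahydro-2H-pyran-2-one
Product: 13 (3R,4R)-3-(ArCH2)-3,4-dimethyltetrahydro-2H-pyran-2-ol (both anomers)
Conditions: i-Bu2AlH (1.2 equiv), CH2Cl2, −78 °C; Rochelle salt work-up
Reagents that add atoms: none
Why: Partial reduction of the lactone at low temperature stops at the aluminium hemiacetal, which gives the lactol on work-up; the anomeric centre is of no consequence.

Step 9
Reactants: 13 (3R,4R)-3-(ArCH2)-3,4-dimethyltetrahydro-2H-pyran-2-ol; 14 allyltributylphosphonium bromide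
Product: 16 (3R,4R,5E)-4-(ArCH2)-3,4-dimethylocta-5,7-dien-1-ol, via phosphorus ylide 15 (not isolated)
Conditions: 14 (3.0 equiv), KN(SiMe3)2 (2.9 equiv), THF, −78 to 0 °C; then 13, 0 to 40 °C
Reagents that add atoms: none
Why: Wittig olefination of the open hydroxy-aldehyde form of the lactol; allylic ylides of trialkylphosphines react under thermodynamic control and should give the (E)-C10=C1 alkene, the excess ylide also serving as base for the lactol hydroxyl.

Step 10
Reactants: 16 (3R,4R,5E)-4-(ArCH2)-3,4-dimethylocta-5,7-dien-1-ol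
Product: 17 (3R,4R,5E)-4-(ArCH2)-3,4-dimethylocta-5,7-dienal
Conditions: Dess–Martin periodinane, NaHCO3, CH2Cl2, 0 °C to rt
Reagents that add atoms: none
Why: Dess–Martin oxidation of the primary alcohol to the C6 aldehyde under buffered, non-acidic conditions that leave the diene and the silyl ether alone.

Step 11
Reactants: 17 (3R,4R,5E)-4-(ArCH2)-3,4-dimethylocta-5,7-dienal; 18 (2-methylprop-1-en-1-yl)magnesium bromide
Product: 19 (6R,7R,8E)-7-(ArCH2)-2,6,7-trimethylundeca-2,8,10-trien-4-ol (both C4 epimers)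
Conditions: 18 (0.5 M in THF, 1.5 equiv), THF, −78 to 0 °C; aq NH4Cl
Reagents that add atoms: none
Why: Grignard addition of the 2-methylpropenyl group to the unhindered aldehyde forms the C5–C6 bond; the carbinol centre is formed without control and is removed in step 12.

Step 12
Reactants: 19 (6R,7R,8E)-7-(ArCH2)-2,6,7-trimethylundeca-2,8,10-trien-4-ol
Product: 20 (6R,7R,8E)-7-(ArCH2)-2,6,7-trimethylundeca-2,8,10-trien-4-one
Conditions: Dess–Martin periodinane, NaHCO3, CH2Cl2, 0 °C to rt
Reagents that add atoms: none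
Why: Dess–Martin oxidation of the allylic alcohol gives the β,β-dimethyl enone without moving the C4=C5 bond out of conjugation.

Step 13
Reactants: 20 (6R,7R,8E)-7-(ArCH2)-2,6,7-trimethylundeca-2,8,10-trien-4-one
Product: 21 (3R,4R,4aR,8aR)-4-(ArCH2)-3,4,8,8-tetramethyl-3,4,4a,7,8,8a-hexahydronaphthalen-1(2H)-one (cis-fused)
Conditions: MeAlCl2 (2.2 equiv), CH2Cl2, −78 to −20 °C
Reagents that add atoms: none
Why: MeAlCl2 binds the C6 carbonyl and lowers the LUMO of the C4=C5 bond, and the (E)-diene on C9 then adds across it in a concerted, asynchronous [4+2] in which the unsubstituted terminus C3 bonds ahead to the cation-like β-carbon C4 while C10 bonds to the α-carbon C5. The closest known reactions are the Lewis-acid-promoted type 1 intramolecular Diels–Alder reactions of deca-1,7,9-trien-3-ones to cis-fused octalones and, for the β,β-disubstituted dienophile, the AlCl3-promoted cycloadditions of 3-methylcyclohex-2-enones with simple dienes. Ring B (C5–C10) is closed by the C5–C10 bond across the four-carbon tether C6–C9 in the fused mode, and ring A (C1–C5, C10) is the new cyclohexene of the cycloaddition, closed by C3–C4 together with C5–C10. C10 is fixed by the diene face that is attacked, which quaternary C9 controls: with the C8 methyl pseudo-equatorial the tether folds so that the large arylmethyl group on C9 points away from the incoming dienophile and C1 ends cis to the C9 methyl; C5 is fixed relative to C10 by the endo arrangement (C6 carbonyl under the diene), which gives the cis ring fusion, and is erased again in step 16. The selectivity the route needs is therefore the diene face, secured by the size difference between CH3 and CH2Ar on C9 and by the (E)-geometry of C10=C1, whereas a trans-fused adduct with the same C10 configuration would converge at alkene 25.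

Step 14
Reactants: 21 (3R,4R,4aR,8aR)-4-(ArCH2)-3,4,8,8-tetramethyl-3,4,4a,7,8,8a-hexahydronaphthalen-1(2H)-one
Product: 22 (3R,4R,4aR,8aR)-4-(ArCH2)-3,4,8,8-tetramethyloctahydronaphthalen-1(2H)-one
Conditions: H2 (1–3 atm), RhCl(PPh3)3 (10 mol %), benzene–EtOH, rt
Reagents that add atoms: none
Why: Homogeneous hydrogenation with RhCl(PPh3)3 saturates the cis-disubstituted C1=C2 bond of ring A and leaves the ketone, the benzyl ethers and the arene untouched.

Step 15
Reactants: 22 (3R,4R,4aR,8aR)-4-(ArCH2)-3,4,8,8-tetramethyloctahydronaphthalen-1(2H)-one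
Product: 23 (1R,3R,4R,4aR,8aR)-4-(ArCH2)-3,4,8,8-tetramethyldecahydronaphthalen-1-ol (6β-alcohol)
Conditions: LiBH(s-Bu)3, THF, −78 to 0 °C; H2O
Reagents that add atoms: none
Why: Hydride reduction of the C6 ketone by the bulky borohydride from the open α-face (the β-face is screened by the axial C1 methylene of the cis-fused ring A) should give the axial 6β-alcohol, trans-diaxial to H5; the new centre is set by substrate control and is removed in step 16.

Step 16
Reactants: 23 (1R,3R,4R,4aR,8aR)-4-(ArCH2)-3,4,8,8-tetramethyldecahydronaphthalen-1-ol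
Product: 25 triisopropylsilyl ether of 4,5-bis(benzyloxy)-2-{[(1R,2R,8aS)-1,2,5,5-tetramethyl-1,2,3,5,6,7,8,8a-octahydronaphthalen-1-yl]methyl}phenol, via dichlorophosphate 24 (not isolated)
Conditions: POCl3 (5 equiv), pyridine, 0 to 60 °C
Reagents that add atoms: none
Why: E2 dehydration through the axial dichlorophosphate, in which anti-periplanar loss of the tertiary axial H5 in the Saytzeff sense should give the trisubstituted C5=C6 alkene, as in the dehydration of axial 6β-hydroxy steroids to 5-enes; loss of the axial H7 to the C6=C7 isomer is the competing path.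

Step 17
Reactants: 25 triisopropylsilyl ether of 4,5-bis(benzyloxy)-2-{[(1R,2R,8aS)-1,2,5,5-tetramethyl-1,2,3,5,6,7,8,8a-octahydronaphthalen-1-yl]methyl}phenol
Product: 26 4,5-bis(benzyloxy)-2-{[(1R,2R,8aS)-1,2,5,5-tetramethyl-1,2,3,5,6,7,8,8a-octahydronaphthalen-1-yl]methyl}phenol
Conditions: Bu4NF (1.1 equiv), AcOH (1.1 equiv), THF, 0 °C
Reagents that add atoms: none
Why: Fluoride cleavage of the aryl silyl ether, buffered with acetic acid, frees the C2' hydroxyl while the benzyl ethers and the alkene are inert.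

Step 18
Reactants: 26 4,5-bis(benzyloxy)-2-{[(1R,2R,8aS)-1,2,5,5-tetramethyl-1,2,3,5,6,7,8,8a-octahydronaphthalen-1-yl]methyl}phenol
Product: 27 2,3-bis(benzyloxy)-6-hydroxy-5-{[(1R,2R,8aS)-1,2,5,5-tetramethyl-1,2,3,5,6,7,8,8a-octahydronaphthalen-1-yl]methyl}benzaldehyde
Conditions: MgCl2 (3 equiv), Et3N (6 equiv), (CH2O)n (10 equiv), THF, reflux, argon
Reagents that add atoms: paraformaldehyde (formaldehyde), C=O
Why: Magnesium-mediated ortho-formylation of the phenol (Casnati–Skattebøl), in which formaldehyde is delivered within the magnesium phenoxide to the only free ortho position, C3', and the resulting benzylic alkoxide is oxidised in situ by a second formaldehyde.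

Step 19
Reactants: 27 2,3-bis(benzyloxy)-6-hydroxy-5-{[(1R,2R,8aS)-1,2,5,5-tetramethyl-1,2,3,5,6,7,8,8a-octahydronaphthalen-1-yl]methyl}benzaldehyde
Product: 28 3,4-bis(benzyloxy)-2-formyl-6-{[(1R,2R,8aS)-1,2,5,5-tetramethyl-1,2,3,5,6,7,8,8a-octahydronaphthalen-1-yl]methyl}phenyl hydrogen sulfate
Conditions: SO3·pyridine (5 equiv), pyridine, 50 °C; aq NaHCO3 work-up, kept as the sodium salt
Reagents that add atoms: sulfur trioxide–pyridine complex, O=S(=O)=O.c1ccncc1
Why: O-Sulfation of the phenol with the sulfur trioxide–pyridine complex, which can only take place at the C2' oxygen because the other two phenolic oxygens are benzylated.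

Step 20
Reactants: 28 3,4-bis(benzyloxy)-2-formyl-6-{[(1R,2R,8aS)-1,2,5,5-tetramethyl-1,2,3,5,6,7,8,8a-octahydronaphthalen-1-yl]methyl}phenyl hydrogen sulfate
Product: 29 2-formyl-3,4-dihydroxy-6-{[(1R,2R,8aS)-1,2,5,5-tetramethyl-1,2,3,5,6,7,8,8a-octahydronaphthalen-1-yl]methyl}phenyl hydrogen sulfate (target)
Conditions: H2 (1 atm), Pd on carbon (10% Pd), EtOAc–MeOH, rt, followed closely; then cation exchange (H+ form), 0 °C
Reagents that add atoms: none
Why: Hydrogenolysis of the two aryl benzyl ethers over palladium on carbon, which should be much faster than reduction of the hindered, chelated salicylaldehyde or of the trisubstituted C5=C6 bond flanked by quaternary C4, and which aryl sulfate salts are known to survive.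

**Compound list**

1 | 2,4,5-trihydroxybenzaldehyde | O=Cc1cc(O)c(O)cc1O | starting material
2 | 4,5-bis(benzyloxy)-2-hydroxybenzaldehyde | O=Cc1cc(OCc2ccccc2)c(OCc2ccccc2)cc1O | intermediate
3 | 4,5-bis(benzyloxy)-2-(triisopropylsilyloxy)benzaldehyde | O=Cc1cc(OCc2ccccc2)c(OCc2ccccc2)cc1O[Si](C(C)C)(C(C)C)C(C)C | intermediate
4 | [4,5-bis(benzyloxy)-2-(triisopropylsilyloxy)phenyl]methanol | OCc1cc(OCc2ccccc2)c(OCc2ccccc2)cc1O[Si](C(C)C)(C(C)C)C(C)C | intermediate
5 | 4,5-bis(benzyloxy)-2-(triisopropylsilyloxy)benzyl bromide | BrCc1cc(OCc2ccccc2)c(OCc2ccccc2)cc1O[Si](C(C)C)(C(C)C)C(C)C | intermediate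
6 | (R)-5-methoxy-3-methyl-5-oxopentanoic acid | COC(=O)C[C@H](C)CC(=O)O | starting material
7 | methyl (R)-5-hydroxy-3-methylpentanoate | COC(=O)C[C@H](C)CCO | intermediate (not isolated)
8 | (R)-4-methyltetrahydro-2H-pyran-2-one | C[C@H]1CC(=O)OCC1 | intermediate
9 | lithium (R)-4-methyl-3,4-dihydro-2H-pyran-6-olate (enolate of 8) | [Li]OC1=C[C@H](C)CCO1 | intermediate (not isolated)
10 | (3S,4R)-3-{[4,5-bis(benzyloxy)-2-(triisopropylsilyloxy)phenyl]methyl}-4-methyltetrahydro-2H-pyran-2-one | C[C@@H]1CCOC(=O)[C@H]1Cc1cc(OCc2ccccc2)c(OCc2ccccc2)cc1O[Si](C(C)C)(C(C)C)C(C)C | intermediate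
11 | lithium (R)-5-{[4,5-bis(benzyloxy)-2-(triisopropylsilyloxy)phenyl]methyl}-4-methyl-3,4-dihydro-2H-pyran-6-olate (enolate of 10) | [Li]OC1=C(Cc2cc(OCc3ccccc3)c(OCc3ccccc3)cc2O[Si](C(C)C)(C(C)C)C(C)C)[C@H](C)CCO1 | intermediate (not isolated)
12 | (3R,4R)-3-{[4,5-bis(benzyloxy)-2-(triisopropylsilyloxy)phenyl]methyl}-3,4-dimethyltetrahydro-2H-pyran-2-one | C[C@@H]1CCOC(=O)[C@]1(C)Cc1cc(OCc2ccccc2)c(OCc2ccccc2)cc1O[Si](C(C)C)(C(C)C)C(C)C | intermediate
13 | (3R,4R)-3-{[4,5-bis(benzyloxy)-2-(triisopropylsilyloxy)phenyl]methyl}-3,4-dimethyltetrahydro-2H-pyran-2-ol (both anomers) | C[C@@H]1CCOC(O)[C@]1(C)Cc1cc(OCc2ccccc2)c(OCc2ccccc2)cc1O[Si](C(C)C)(C(C)C)C(C)C | intermediate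
14 | allyltributylphosphonium bromide | C=CC[P+](CCCC)(CCCC)CCCC.[Br-] | starting material
15 | tributyl(prop-2-en-1-ylidene)phosphorane | C=CC=P(CCCC)(CCCC)CCCC | intermediate (not isolated)
16 | (3R,4R,5E)-4-{[4,5-bis(benzyloxy)-2-(triisopropylsilyloxy)phenyl]methyl}-3,4-dimethylocta-5,7-dien-1-ol | C[C@H](CCO)[C@@](C)(Cc1cc(OCc2ccccc2)c(OCc2ccccc2)cc1O[Si](C(C)C)(C(C)C)C(C)C)/C=C/C=C | intermediate
17 | (3R,4R,5E)-4-{[4,5-bis(benzyloxy)-2-(triisopropylsilyloxy)phenyl]methyl}-3,4-dimethylocta-5,7-dienal | C[C@H](CC=O)[C@@](C)(Cc1cc(OCc2ccccc2)c(OCc2ccccc2)cc1O[Si](C(C)C)(C(C)C)C(C)C)/C=C/C=C | intermediate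
18 | (2-methylprop-1-en-1-yl)magnesium bromide | CC(C)=C[Mg]Br | starting material
19 | (6R,7R,8E)-7-{[4,5-bis(benzyloxy)-2-(triisopropylsilyloxy)phenyl]methyl}-2,6,7-trimethylundeca-2,8,10-trien-4-ol (both C4 epimers) | C[C@H](CC(O)C=C(C)C)[C@@](C)(Cc1cc(OCc2ccccc2)c(OCc2ccccc2)cc1O[Si](C(C)C)(C(C)C)C(C)C)/C=C/C=C | intermediate
20 | (6R,7R,8E)-7-{[4,5-bis(benzyloxy)-2-(triisopropylsilyloxy)phenyl]methyl}-2,6,7-trimethylundeca-2,8,10-trien-4-one | C[C@H](CC(=O)C=C(C)C)[C@@](C)(Cc1cc(OCc2ccccc2)c(OCc2ccccc2)cc1O[Si](C(C)C)(C(C)C)C(C)C)/C=C/C=C | intermediate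
21 | (3R,4R,4aR,8aR)-4-{[4,5-bis(benzyloxy)-2-(triisopropylsilyloxy)phenyl]methyl}-3,4,8,8-tetramethyl-3,4,4a,7,8,8a-hexahydronaphthalen-1(2H)-one | C[C@@H]1CC(=O)[C@@H]2[C@@H](C=CCC2(C)C)[C@]1(C)Cc1cc(OCc2ccccc2)c(OCc2ccccc2)cc1O[Si](C(C)C)(C(C)C)C(C)C | intermediate
22 | (3R,4R,4aR,8aR)-4-{[4,5-bis(benzyloxy)-2-(triisopropylsilyloxy)phenyl]methyl}-3,4,8,8-tetramethyloctahydronaphthalen-1(2H)-one | C[C@@H]1CC(=O)[C@@H]2[C@@H](CCCC2(C)C)[C@]1(C)Cc1cc(OCc2ccccc2)c(OCc2ccccc2)cc1O[Si](C(C)C)(C(C)C)C(C)C | intermediate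
23 | (1R,3R,4R,4aR,8aR)-4-{[4,5-bis(benzyloxy)-2-(triisopropylsilyloxy)phenyl]methyl}-3,4,8,8-tetramethyldecahydronaphthalen-1-ol | C[C@@H]1C[C@@H](O)[C@@H]2[C@@H](CCCC2(C)C)[C@]1(C)Cc1cc(OCc2ccccc2)c(OCc2ccccc2)cc1O[Si](C(C)C)(C(C)C)C(C)C | intermediate
24 | (1R,3R,4R,4aR,8aR)-4-{[4,5-bis(benzyloxy)-2-(triisopropylsilyloxy)phenyl]methyl}-3,4,8,8-tetramethyldecahydronaphthalen-1-yl phosphorodichloridate | C[C@@H]1C[C@@H](OP(=O)(Cl)Cl)[C@@H]2[C@@H](CCCC2(C)C)[C@]1(C)Cc1cc(OCc2ccccc2)c(OCc2ccccc2)cc1O[Si](C(C)C)(C(C)C)C(C)C | intermediate (not isolated)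
25 | {4,5-bis(benzyloxy)-2-{[(1R,2R,8aS)-1,2,5,5-tetramethyl-1,2,3,5,6,7,8,8a-octahydronaphthalen-1-yl]methyl}phenoxy}triisopropylsilane | C[C@@H]1CC=C2[C@@H](CCCC2(C)C)[C@]1(C)Cc1cc(OCc2ccccc2)c(OCc2ccccc2)cc1O[Si](C(C)C)(C(C)C)C(C)C | intermediate
26 | 4,5-bis(benzyloxy)-2-{[(1R,2R,8aS)-1,2,5,5-tetramethyl-1,2,3,5,6,7,8,8a-octahydronaphthalen-1-yl]methyl}phenol | C[C@@H]1CC=C2[C@@H](CCCC2(C)C)[C@]1(C)Cc1cc(OCc2ccccc2)c(OCc2ccccc2)cc1O | intermediate
27 | 2,3-bis(benzyloxy)-6-hydroxy-5-{[(1R,2R,8aS)-1,2,5,5-tetramethyl-1,2,3,5,6,7,8,8a-octahydronaphthalen-1-yl]methyl}benzaldehyde | C[C@@H]1CC=C2[C@@H](CCCC2(C)C)[C@]1(C)Cc1cc(OCc2ccccc2)c(OCc2ccccc2)c(C=O)c1O | intermediate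
28 | 3,4-bis(benzyloxy)-2-formyl-6-{[(1R,2R,8aS)-1,2,5,5-tetramethyl-1,2,3,5,6,7,8,8a-octahydronaphthalen-1-yl]methyl}phenyl hydrogen sulfate | C[C@@H]1CC=C2[C@@H](CCCC2(C)C)[C@]1(C)Cc1cc(OCc2ccccc2)c(OCc2ccccc2)c(C=O)c1OS(=O)(=O)O | intermediate
29 | 2-formyl-3,4-dihydroxy-6-{[(1R,2R,8aS)-1,2,5,5-tetramethyl-1,2,3,5,6,7,8,8a-octahydronaphthalen-1-yl]methyl}phenyl hydrogen sulfate | C[C@@H]1CC=C2[C@@H](CCCC2(C)C)[C@]1(C)Cc1cc(O)c(O)c(C=O)c1OS(=O)(=O)O | target

**Step count and risks**

Total step count: 20. Longest linear sequence: 19 steps (steps 1–4, then 6–20, from 2,4,5-trihydroxybenzaldehyde).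

Steps most likely to fail:

1. Step 13. The MeAlCl2 complex of the β,β-disubstituted enone may add too slowly, so that cationic oligomerisation of the diene, attack of the Lewis acid on the ether groups, or erosion of the facial bias at C10 takes over. The fallback replaces the enone by an alkynone, a smaller and more reactive dienophile with no endo/exo question. It sets out from aldehyde 17. Addition of 1-propynylmagnesium bromide gives (6R,7R,8E)-7-(ArCH2)-6,7-dimethylundeca-8,10-dien-2-yn-4-ol F1, and Dess–Martin oxidation gives alkynone F2. Heating in toluene (110 °C, or Me2AlCl at low temperature) should give the intramolecular Diels–Alder adduct, the cyclohexa-1,4-diene-fused enone F3, in which C10 is the only new stereocentre and is set by the same facial bias. Conjugate addition of Me2CuLi brings in the second C4 methyl, and the resulting C5=C6 enolate is trapped with N-(5-chloropyridin-2-yl)triflimide as enol triflate F4. Reduction with Pd(OAc)2, PPh3, HCO2H and n-Bu3N in DMF gives diene F5, and hydrogenation over RhCl(PPh3)3 reduces only the disubstituted C1=C2 bond. The route is rejoined at alkene 25, and steps 14–16 are not needed. Because the alkene position then comes from a regiodefined enolate, the same detour also serves should the elimination of step 16 go toward C7.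

2. Step 20. During hydrogenolysis the aldehyde may be reduced, or the sulfate may be lost by solvolysis as the catechol is set free. The fallback sets out from phenol 27 and carries the sulfate as a protected diester. 2,2,2-Trichloroethyl chlorosulfate with Et3N and DMAP in THF gives the aryl 2,2,2-trichloroethyl sulfate F6. The benzyl ethers are then removed without hydrogen by BCl3 and pentamethylbenzene in CH2Cl2 at −78 °C, giving catechol F7. Zinc dust and HCO2NH4 in MeOH cleave the trichloroethyl group, and cation exchange returns the route at target 29.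

3. Step 18. Attack of the magnesium-bound formaldehyde at C3', which lies between the phenoxide and a benzyloxy group, may be too slow, so that the electron-rich phenol is recovered or oxidised. The fallback sets out from phenol 26. Ortho-bromination with NBS and catalytic i-Pr2NH in CH2Cl2 (the para position is occupied) gives 3,4-bis(benzyloxy)-2-bromo-6-(terpenylmethyl)phenol F8. Treatment with n-BuLi (2.2 equiv) in THF at −78 °C deprotonates the phenol and exchanges bromine for lithium, and DMF then gives the aldehyde. The route is rejoined at 27.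

**Further compounds**

F1 | step 13 | (6R,7R,8E)-7-{[4,5-bis(benzyloxy)-2-(triisopropylsilyloxy)phenyl]methyl}-6,7-dimethylundeca-8,10-dien-2-yn-4-ol (both C4 epimers) | C[C@H](CC(O)C#CC)[C@@](C)(Cc1cc(OCc2ccccc2)c(OCc2ccccc2)cc1O[Si](C(C)C)(C(C)C)C(C)C)/C=C/C=C
F2 | step 13 | (6R,7R,8E)-7-{[4,5-bis(benzyloxy)-2-(triisopropylsilyloxy)phenyl]methyl}-6,7-dimethylundeca-8,10-dien-2-yn-4-one | C[C@H](CC(=O)C#CC)[C@@](C)(Cc1cc(OCc2ccccc2)c(OCc2ccccc2)cc1O[Si](C(C)C)(C(C)C)C(C)C)/C=C/C=C
F3 | step 13 | (3R,4R,4aS)-4-{[4,5-bis(benzyloxy)-2-(triisopropylsilyloxy)phenyl]methyl}-3,4,8-trimethyl-3,4,4a,7-tetrahydronaphthalen-1(2H)-one | C[C@@H]1CC(=O)C2=C(C)CC=C[C@H]2[C@]1(C)Cc1cc(OCc2ccccc2)c(OCc2ccccc2)cc1O[Si](C(C)C)(C(C)C)C(C)C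
F4 | step 13 | (3R,4R,4aS)-4-{[4,5-bis(benzyloxy)-2-(triisopropylsilyloxy)phenyl]methyl}-3,4,8,8-tetramethyl-2,3,4,4a,7,8-hexahydronaphthalen-1-yl trifluoromethanesulfonate | C[C@@H]1CC(OS(=O)(=O)C(F)(F)F)=C2[C@@H](C=CCC2(C)C)[C@]1(C)Cc1cc(OCc2ccccc2)c(OCc2ccccc2)cc1O[Si](C(C)C)(C(C)C)C(C)C
F5 | step 13 | {4,5-bis(benzyloxy)-2-{[(1R,2R,8aS)-1,2,5,5-tetramethyl-1,2,3,5,6,8a-hexahydronaphthalen-1-yl]methyl}phenoxy}triisopropylsilane | C[C@@H]1CC=C2[C@@H](C=CCC2(C)C)[C@]1(C)Cc1cc(OCc2ccccc2)c(OCc2ccccc2)cc1O[Si](C(C)C)(C(C)C)C(C)C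
F6 | step 20 | 3,4-bis(benzyloxy)-2-formyl-6-{[(1R,2R,8aS)-1,2,5,5-tetramethyl-1,2,3,5,6,7,8,8a-octahydronaphthalen-1-yl]methyl}phenyl 2,2,2-trichloroethyl sulfate | C[C@@H]1CC=C2[C@@H](CCCC2(C)C)[C@]1(C)Cc1cc(OCc2ccccc2)c(OCc2ccccc2)c(C=O)c1OS(=O)(=O)OCC(Cl)(Cl)Cl
F7 | step 20 | 2-formyl-3,4-dihydroxy-6-{[(1R,2R,8aS)-1,2,5,5-tetramethyl-1,2,3,5,6,7,8,8a-octahydronaphthalen-1-yl]methyl}phenyl 2,2,2-trichloroethyl sulfate | C[C@@H]1CC=C2[C@@H](CCCC2(C)C)[C@]1(C)Cc1cc(O)c(O)c(C=O)c1OS(=O)(=O)OCC(Cl)(Cl)Cl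
F8 | step 18 | 3,4-bis(benzyloxy)-2-bromo-6-{[(1R,2R,8aS)-1,2,5,5-tetramethyl-1,2,3,5,6,7,8,8a-octahydronaphthalen-1-yl]methyl}phenol | C[C@@H]1CC=C2[C@@H](CCCC2(C)C)[C@]1(C)Cc1cc(OCc2ccccc2)c(OCc2ccccc2)c(Br)c1O
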